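## Retrosynthetic overview

- Kanzonol I comes from its aryl silyl ether; the chroman O1–C2 bond is the key bond, closed last by an intramolecular copper-mediated C(sp3)–O coupling of the ring A phenol with a primary alkylboronate.
- The boronate, which carries the C3 stereocentre, comes from enantioselective anti-Markovnikov hydroboration of a 2-(2-arylallyl)phenol.
- The allylphenol comes from aromatic Claisen rearrangement of an aryl 2-arylallyl ether, itself made by Negishi coupling of a ring B chromenylzinc with the 2-bromoallyl ether of the ring A phenol.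
- Ring A phenol: 1,3-dimethoxybenzene, lithiation and prenylation, then C–H borylation and oxidation. Ring B: 4-bromoresorcinol, mono-silylation, dimethylpropargyl ether, Claisen/electrocyclisation.
- Ring order: the pyran ring of the ring B chromene is formed first, the chroman heterocycle (ring C) last.

Assumption: L* is 2-[(4S)-4-tert-butyl-4,5-dihydro-1,3-oxazol-2-yl]-6-[1-(2,6-diisopropylphenylimino)ethyl]pyridine, and its complex (L*)CoCl2 is assumed to give the R boronate; if the first run gives S, the 4R ligand is used instead.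

## Route

Step 1
Reactants: 1 1,3-dimethoxybenzene; 2 1-bromo-3-methylbut-2-ene (prenyl bromide)
Product: 4 1,3-dimethoxy-2-(3-methylbut-2-en-1-yl)benzene, via 2,6-dimethoxyphenyllithium 3 (not isolated)
Conditions: n-BuLi, THF, 0 °C to rt; then 2, −78 °C to rt
Reagents that add atoms: none
Why: Directed ortho-lithiation at the carbon between the two methoxy groups, then SN2 alkylation of the aryllithium by the allylic bromide, is a standard route to 2-prenylresorcinol dimethyl ether.

Step 2
Reactants: 4 1,3-dimethoxy-2-(3-methylbut-2-en-1-yl)benzene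
Product: 6 3,5-dimethoxy-4-(3-methylbut-2-en-1-yl)phenol, via arylboronic pinacol ester 5 (not isolated)
Conditions: [Ir(OMe)(cod)]2 (1.5 mol %), 4,4'-di-tert-butyl-2,2'-bipyridine (3 mol %), B2pin2 (0.55 equiv), THF, 80 °C; then aq NaOH, 30% H2O2, 0 °C to rt
Reagents that add atoms: hydrogen peroxide, OO (the phenol oxygen); bis(pinacolato)diboron, CC1(C)OB(OC1(C)C)B1OC(C)(C)C(C)(C)O1 (its boron stays only in 5)
Why: Sterically controlled iridium-catalysed C–H borylation goes to the only ring C–H without an ortho substituent, and basic peroxide oxidation of the C–B bond gives the symmetric phenol without touching the trisubstituted alkene.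

Step 3
Reactants: 6 3,5-dimethoxy-4-(3-methylbut-2-en-1-yl)phenol; 7 2,3-dibromoprop-1-ene
Product: 8 5-[(2-bromoprop-2-en-1-yl)oxy]-1,3-dimethoxy-2-(3-methylbut-2-en-1-yl)benzene
Conditions: K2CO3, acetone, 56 °C
Reagents that add atoms: none
Why: Williamson etherification: the phenoxide displaces the allylic bromide while the vinylic bromide is inert to SN2.

Step 4
Reactants: 9 4-bromobenzene-1,3-diol (4-bromoresorcinol)
Product: 10 2-bromo-5-(triisopropylsilyloxy)phenol
Conditions: TIPSCl (1.0 equiv), imidazole, DMF, −10 °C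
Reagents that add atoms: triisopropylsilyl chloride, CC(C)[Si](Cl)(C(C)C)C(C)C
Why: Sterically controlled silylation: the bulky silyl chloride takes the unhindered hydroxyl para to bromine much faster than the hydroxyl flanked by bromine.

Step 5
Reactants: 10 2-bromo-5-(triisopropylsilyloxy)phenol; 11 3-chloro-3-methylbut-1-yne
Product: 12 1-bromo-2-[(2-methylbut-3-yn-2-yl)oxy]-4-(triisopropylsilyloxy)benzene
Conditions: DBU, CuCl2 (1 mol %), anhydrous MeCN, 0 °C
Reagents that add atoms: none
Why: Copper-catalysed propargylic etherification of a phenol with the tertiary propargylic chloride is the standard mild route to aryl 1,1-dimethylpropargyl ethers, and the silyl ether survives the anhydrous conditions.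

Step 6
Reactants: 12 1-bromo-2-[(2-methylbut-3-yn-2-yl)oxy]-4-(triisopropylsilyloxy)benzene
Product: 14 8-bromo-2,2-dimethyl-5-(triisopropylsilyloxy)-2H-chromene, via allenylphenol 13 (not isolated)
Conditions: PhNEt2, 180 °C
Reagents that add atoms: none
Why: Aryl propargyl ether Claisen rearrangement: the [3,3] shift can end productively only at the one unsubstituted ortho carbon, and tautomerisation to 13, a [1,5]-H shift and oxa-6π electrocyclisation give the chromene with its ring oxygen next to bromine.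

Step 7
Reactants: 14 8-bromo-2,2-dimethyl-5-(triisopropylsilyloxy)-2H-chromene; 8 5-[(2-bromoprop-2-en-1-yl)oxy]-1,3-dimethoxy-2-(3-methylbut-2-en-1-yl)benzene
Product: 17 8-{3-[3,5-dimethoxy-4-(3-methylbut-2-en-1-yl)phenoxy]prop-1-en-2-yl}-2,2-dimethyl-5-(triisopropylsilyloxy)-2H-chromene, via chromen-8-yllithium 15 (not isolated), via chromen-8-ylzinc chloride 16 (not isolated)
Conditions: n-BuLi, THF, −78 °C; ZnCl2, −78 °C to rt; then 8, Pd(PPh3)4 (5 mol %), 50 °C
Reagents that add atoms: none
Why: One-pot Negishi coupling: bromine–lithium exchange and transmetalation give an arylzinc that couples with the vinyl bromide after its oxidative addition to zerovalent palladium, faster than any ionisation of the electron-rich aryl allyl ether.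

Step 8
Reactants: 17 8-{3-[3,5-dimethoxy-4-(3-methylbut-2-en-1-yl)phenoxy]prop-1-en-2-yl}-2,2-dimethyl-5-(triisopropylsilyloxy)-2H-chromene
Product: 19 2-{2-[2,2-dimethyl-5-(triisopropylsilyloxy)-2H-chromen-8-yl]prop-2-en-1-yl}-3,5-dimethoxy-4-(3-methylbut-2-en-1-yl)phenol, via ortho-dienone 18 (not isolated)
Conditions: PhNEt2, 180 °C
Reagents that add atoms: none
Why: Aromatic Claisen rearrangement: the [3,3] shift delivers the 2-arylallyl unit to either of the two equivalent ortho carbons and dienone 18 tautomerises to the phenol, while the basic solvent suppresses acid-promoted Markovnikov ring closure.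

Step 9
Reactants: 19 2-{2-[2,2-dimethyl-5-(triisopropylsilyloxy)-2H-chromen-8-yl]prop-2-en-1-yl}-3,5-dimethoxy-4-(3-methylbut-2-en-1-yl)phenol
Product: 22 2-{(2R)-2-[2,2-dimethyl-5-(triisopropylsilyloxy)-2H-chromen-8-yl]-3-(4,4,5,5-tetramethyl-1,3,2-dioxaborolan-2-yl)propyl}-3,5-dimethoxy-4-(3-methylbut-2-en-1-yl)phenol, via O-boryl alkene 20 (not isolated), via O-boryl alkylboronate 21 (not isolated)
Conditions: HBpin (2.5 equiv), (L*)CoCl2 (3 mol %), NaBHEt3 (9 mol %), THF, 25 °C; aq NH4Cl work-up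
Reagents that add atoms: pinacolborane, [H]B1OC(C)(C)C(C)(C)O1
Why: Cobalt-hydride-catalysed enantioselective anti-Markovnikov hydroboration of a 1,1-disubstituted aryl alkene: HBpin first caps the phenol as its borate ester, Co–H then adds to the only 1,1-disubstituted alkene with boron going to CH2, and the chiral ligand selects the alkene face that receives hydrogen so that C3 is set as R; the prenyl and chromene double bonds are too hindered to react.

Step 10
Reactants: 22 2-{(2R)-2-[2,2-dimethyl-5-(triisopropylsilyloxy)-2H-chromen-8-yl]-3-(4,4,5,5-tetramethyl-1,3,2-dioxaborolan-2-yl)propyl}-3,5-dimethoxy-4-(3-methylbut-2-en-1-yl)phenol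
Product: 23 (3R)-5,7-dimethoxy-6-(3-methylbut-2-en-1-yl)-3-[2,2-dimethyl-5-(triisopropylsilyloxy)-2H-chromen-8-yl]-3,4-dihydro-2H-chromene
Conditions: Cu(OAc)2 (20 mol %), 2,2'-bipyridine (20 mol %), K3PO4 (1.5 equiv), (t-BuO)2 (2 equiv), toluene, 60 °C, Ar
Reagents that add atoms: none
Why: Proposed new method: an intramolecular Chan–Lam-type C(sp3)–O coupling in which the phenoxide binds boron to form a seven-membered borate, this hands the primary alkyl group (by transmetalation or as a radical) to the divalent copper phenoxide, oxidation by the peroxide gives a trivalent copper alkyl aryloxide, and C–O reductive elimination closes the six-membered ring and releases monovalent copper; C3 takes no part and stays R; the closest known reaction type is the intermolecular copper-mediated O-alkylation and O-cyclopropylation of phenols with alkylboron reagents, which has not been shown as a chroman-forming ring closure of a β-stereogenic primary alkylboronate.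

Step 11
Reactants: 23 (3R)-5,7-dimethoxy-6-(3-methylbut-2-en-1-yl)-3-[2,2-dimethyl-5-(triisopropylsilyloxy)-2H-chromen-8-yl]-3,4-dihydro-2H-chromene
Product: 24 Kanzonol I, 8-[(3R)-5,7-dimethoxy-6-(3-methylbut-2-en-1-yl)-3,4-dihydro-2H-chromen-3-yl]-2,2-dimethyl-2H-chromen-5-ol
Conditions: TBAF, AcOH, THF, 0 °C
Reagents that add atoms: none
Why: Fluoride desilylation of the aryl silyl ether, buffered with AcOH so the electron-rich phenoxide is not left in base, frees the 4'-hydroxyl without touching C3, the alkenes or the methyl ethers.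

## Compound list

1 | 1,3-dimethoxybenzene | COc1cccc(OC)c1 | starting material
2 | 1-bromo-3-methylbut-2-ene (prenyl bromide) | CC(C)=CCBr | starting material
3 | 2,6-dimethoxyphenyllithium | [Li]c1c(OC)cccc1OC | intermediate
4 | 1,3-dimethoxy-2-(3-methylbut-2-en-1-yl)benzene | COc1cccc(OC)c1CC=C(C)C | intermediate
5 | 2-[3,5-dimethoxy-4-(3-methylbut-2-en-1-yl)phenyl]-4,4,5,5-tetramethyl-1,3,2-dioxaborolane | COc1cc(B2OC(C)(C)C(C)(C)O2)cc(OC)c1CC=C(C)C | intermediate
6 | 3,5-dimethoxy-4-(3-methylbut-2-en-1-yl)phenol | COc1cc(O)cc(OC)c1CC=C(C)C | intermediate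
7 | 2,3-dibromoprop-1-ene | C=C(Br)CBr | starting material
8 | 5-[(2-bromoprop-2-en-1-yl)oxy]-1,3-dimethoxy-2-(3-methylbut-2-en-1-yl)benzene | COc1cc(OCC(Br)=C)cc(OC)c1CC=C(C)C | intermediate
9 | 4-bromobenzene-1,3-diol (4-bromoresorcinol) | Oc1ccc(Br)c(O)c1 | starting material
10 | 2-bromo-5-(triisopropylsilyloxy)phenol | Oc1cc(O[Si](C(C)C)(C(C)C)C(C)C)ccc1Br | intermediate
11 | 3-chloro-3-methylbut-1-yne | CC(C)(Cl)C#C | starting material
12 | 1-bromo-2-[(2-methylbut-3-yn-2-yl)oxy]-4-(triisopropylsilyloxy)benzene | C#CC(C)(C)Oc1cc(O[Si](C(C)C)(C(C)C)C(C)C)ccc1Br | intermediate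
13 | 6-bromo-2-(3-methylbuta-1,2-dien-1-yl)-3-(triisopropylsilyloxy)phenol | Oc1c(C=C=C(C)C)c(O[Si](C(C)C)(C(C)C)C(C)C)ccc1Br | intermediate
14 | 8-bromo-2,2-dimethyl-5-(triisopropylsilyloxy)-2H-chromene | CC1(C)C=Cc2c(O[Si](C(C)C)(C(C)C)C(C)C)ccc(Br)c2O1 | intermediate
15 | [2,2-dimethyl-5-(triisopropylsilyloxy)-2H-chromen-8-yl]lithium | [Li]c1ccc(O[Si](C(C)C)(C(C)C)C(C)C)c2C=CC(C)(C)Oc12 | intermediate
16 | [2,2-dimethyl-5-(triisopropylsilyloxy)-2H-chromen-8-yl]zinc chloride | Cl[Zn]c1ccc(O[Si](C(C)C)(C(C)C)C(C)C)c2C=CC(C)(C)Oc12 | intermediate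
17 | 8-{3-[3,5-dimethoxy-4-(3-methylbut-2-en-1-yl)phenoxy]prop-1-en-2-yl}-2,2-dimethyl-5-(triisopropylsilyloxy)-2H-chromene | COc1cc(OCC(=C)c2ccc(O[Si](C(C)C)(C(C)C)C(C)C)c3C=CC(C)(C)Oc23)cc(OC)c1CC=C(C)C | intermediate
18 | 6-{2-[2,2-dimethyl-5-(triisopropylsilyloxy)-2H-chromen-8-yl]prop-2-en-1-yl}-3,5-dimethoxy-4-(3-methylbut-2-en-1-yl)cyclohexa-2,4-dien-1-one (transient, C6 unspecified) | O=C1C=C(OC)C(CC=C(C)C)=C(OC)C1CC(=C)c1ccc(O[Si](C(C)C)(C(C)C)C(C)C)c2C=CC(C)(C)Oc12 | intermediate
19 | 2-{2-[2,2-dimethyl-5-(triisopropylsilyloxy)-2H-chromen-8-yl]prop-2-en-1-yl}-3,5-dimethoxy-4-(3-methylbut-2-en-1-yl)phenol | COc1cc(O)c(CC(=C)c2ccc(O[Si](C(C)C)(C(C)C)C(C)C)c3C=CC(C)(C)Oc23)c(OC)c1CC=C(C)C | intermediate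
20 | O-(pinacolboryl) ester of 19 (aryl–O–Bpin, alkene intact) | COc1cc(OB2OC(C)(C)C(C)(C)O2)c(CC(=C)c2ccc(O[Si](C(C)C)(C(C)C)C(C)C)c3C=CC(C)(C)Oc23)c(OC)c1CC=C(C)C | intermediate
21 | O-(pinacolboryl) ester of 22 (aryl–O–Bpin and (2R)-CH2–Bpin) | COc1cc(OB2OC(C)(C)C(C)(C)O2)c(C[C@H](c2ccc(O[Si](C(C)C)(C(C)C)C(C)C)c3C=CC(C)(C)Oc23)CB2OC(C)(C)C(C)(C)O2)c(OC)c1CC=C(C)C | intermediate
22 | 2-{(2R)-2-[2,2-dimethyl-5-(triisopropylsilyloxy)-2H-chromen-8-yl]-3-(4,4,5,5-tetramethyl-1,3,2-dioxaborolan-2-yl)propyl}-3,5-dimethoxy-4-(3-methylbut-2-en-1-yl)phenol | COc1cc(O)c(C[C@H](c2ccc(O[Si](C(C)C)(C(C)C)C(C)C)c3C=CC(C)(C)Oc23)CB2OC(C)(C)C(C)(C)O2)c(OC)c1CC=C(C)C | intermediate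
23 | (3R)-5,7-dimethoxy-6-(3-methylbut-2-en-1-yl)-3-[2,2-dimethyl-5-(triisopropylsilyloxy)-2H-chromen-8-yl]-3,4-dihydro-2H-chromene | COc1cc2c(c(OC)c1CC=C(C)C)C[C@H](c1ccc(O[Si](C(C)C)(C(C)C)C(C)C)c3C=CC(C)(C)Oc13)CO2 | intermediate
24 | Kanzonol I, 8-[(3R)-5,7-dimethoxy-6-(3-methylbut-2-en-1-yl)-3,4-dihydro-2H-chromen-3-yl]-2,2-dimethyl-2H-chromen-5-ol | COc1cc2c(c(OC)c1CC=C(C)C)C[C@H](c1ccc(O)c3c1OC(C)(C)C=C3)CO2 | target

## Step count and risks

Total steps: 11. Longest linear sequence: 8 steps (1, 2, 3, 7, 8, 9, 10, 11 from compound 1; equally 4, 5, 6, 7, 8, 9, 10, 11 from compound 9).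

The three steps most likely to fail:

Step 10, the proposed new cyclisation. The electron-rich phenol may be oxidised by the copper/peroxide system, or the primary alkylboronate may transfer too slowly. The fallback uses known chemistry, sets out from 22 and comes back at 23. Oxidation of the C–B bond with NaBO3·4H2O in THF/water gives 2-{(2R)-2-[2,2-dimethyl-5-(triisopropylsilyloxy)-2H-chromen-8-yl]-3-hydroxypropyl}-3,5-dimethoxy-4-(3-methylbut-2-en-1-yl)phenol F1. Mitsunobu ring closure of its primary alcohol onto the one free phenol (PPh3, DIAD, THF, 0 °C to rt) then gives 23 with C3 untouched.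

Step 9, the asymmetric hydroboration. The ortho-substituted aryl group and the bulky benzylic arm may lower the enantioselectivity, and the chromene alkene may compete. The fallback replaces asymmetric catalysis by resolution, sets out from 19 and comes back at 23. Hydroboration with 9-BBN (THF, 0 °C to rt), which selects the 1,1-disubstituted alkene on steric grounds, and oxidation with NaBO3·4H2O give racemic 2-{2-[2,2-dimethyl-5-(triisopropylsilyloxy)-2H-chromen-8-yl]-3-hydroxypropyl}-3,5-dimethoxy-4-(3-methylbut-2-en-1-yl)phenol F2. Preparative chromatography on a chiral stationary phase separates the R enantiomer, which is the alcohol F1 described above, and the same Mitsunobu closure leads to 23.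

Step 8, the aromatic Claisen rearrangement. At 180 °C the new phenol may add across the electron-rich 1,1-disubstituted styrene to give a 2-aryl-2-methyl-2,3-dihydrobenzofuran. The fallback does the sigmatropic shift before the acid-sensitive styrene exists, sets out from 8 (and 14) and comes back at 19. Heating 8 in PhNEt2 at 170 °C gives 2-(2-bromoprop-2-en-1-yl)-3,5-dimethoxy-4-(3-methylbut-2-en-1-yl)phenol F3. Separately, 14 is lithiated to 15 (n-BuLi, THF, −78 °C), quenched with B(Oi-Pr)3 and worked up with dilute HCl to give [2,2-dimethyl-5-(triisopropylsilyloxy)-2H-chromen-8-yl]boronic acid F4. Suzuki–Miyaura coupling of F3 with F4 (Pd(OAc)2, SPhos, K3PO4, THF/water, 50 °C), which tolerates the free phenol, gives 19.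

## Further compounds

F1 | step 10 | 2-{(2R)-2-[2,2-dimethyl-5-(triisopropylsilyloxy)-2H-chromen-8-yl]-3-hydroxypropyl}-3,5-dimethoxy-4-(3-methylbut-2-en-1-yl)phenol | COc1cc(O)c(C[C@H](c2ccc(O[Si](C(C)C)(C(C)C)C(C)C)c3C=CC(C)(C)Oc23)CO)c(OC)c1CC=C(C)C
F2 | step 9 | racemic 2-{2-[2,2-dimethyl-5-(triisopropylsilyloxy)-2H-chromen-8-yl]-3-hydroxypropyl}-3,5-dimethoxy-4-(3-methylbut-2-en-1-yl)phenol | COc1cc(O)c(CC(c2ccc(O[Si](C(C)C)(C(C)C)C(C)C)c3C=CC(C)(C)Oc23)CO)c(OC)c1CC=C(C)C
F3 | step 8 | 2-(2-bromoprop-2-en-1-yl)-3,5-dimethoxy-4-(3-methylbut-2-en-1-yl)phenol | COc1cc(O)c(CC(Br)=C)c(OC)c1CC=C(C)C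
F4 | step 8 | [2,2-dimethyl-5-(triisopropylsilyloxy)-2H-chromen-8-yl]boronic acid | OB(O)c1ccc(O[Si](C(C)C)(C(C)C)C(C)C)c2C=CC(C)(C)Oc12
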